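## Retrosynthetic overview

1. The last step is global O-demethylation. Before it, the dihydrofuran is cut at O–C(ring B) and at C-8a–C-7a, giving fluoroarene 20 and 4-methoxybenzaldehyde; forward, a benzylic carbanion adds to the aldehyde and the alkoxide then displaces fluoride (formal [3+2]).
2. Enabling feature: C-8a is the only CH2 flanked by two benzene rings (rings A and B), and the ring-B carbon ortho to it is the one that carries the furan oxygen. With fluorine on that carbon, C-8a (nucleophile) and C–F (electrophile) form a 1,3-pair that can take up a C=O unit.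
3. The indane five-membered ring (C-7c to ring C) comes from Friedel–Crafts closure of an aldehyde-derived carbinol on the eight-membered ring.
4. The eight-membered ring comes from a two-carbon ring expansion: 3-fluoro-5-methoxybenzyne (ring B) inserts into the C(=O)–C(α) bond of a tetralone β-ketoester. C-7b is then reset by DDQ oxidation and ionic hydrogenation.
5. The tetralone comes from a Staunton–Weinreb annulation of an o-benzyl benzoate (ring A) with an 8-phenylmenthyl cinnamate (ring C), which sets C-8b. Ring order: six-membered carbocycle, eight-membered ring, indane five-ring, dihydrofuran.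

Key step: step 12

Locants: C-7a is the O–CH(aryl) of the dihydrofuran and C-8a the other dihydrofuran CH (between rings A and B). C-7b is the CH(aryl) of the eight-membered ring. C-8b and C-8c are the two CH groups shared by the eight-membered ring and the indane (C-8b on ring C, C-8c on ring B). C-7c is the CH(aryl) of the indane. Ring A is fused to the eight-membered ring only, ring B is shared by the eight-membered ring and the dihydrofuran, ring C is the indane arene.

Assumption: the 8-phenylmenthyl cinnamate is taken to react as its s-trans conformer on the face away from the stacked phenyl ring, as in cuprate additions to such enoates. The auxiliary enantiomer is chosen to deliver the required C-8b configuration.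

Compounds 1, 2, 4, 5, 9, 18 and 21 are taken as commercially available.

## Route

Step 1
Reactants: 1 methyl 2-bromo-3,5-dimethoxybenzoate; 2 (4-methoxybenzyl)zinc chloride
Product: 3 methyl 3,5-dimethoxy-2-(4-methoxybenzyl)benzoate
Conditions: Pd(OAc)2 (cat.), 2-dicyclohexylphosphino-2',6'-dimethoxybiphenyl, THF, 60 °C
Reagents that add atoms: none
Why: Negishi sp2–sp3 cross-coupling, in which the benzylzinc reagent tolerates the ester and the dialkylbiarylphosphine ligand handles the doubly ortho-substituted bromide; no stereocentre is formed.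

Step 2
Reactants: 4 (E)-3-(3,5-dimethoxyphenyl)prop-2-enoic acid; 5 8-phenylmenthol (enantiomer giving 3R in step 3)
Product: 6 8-phenylmenthyl (E)-3-(3,5-dimethoxyphenyl)prop-2-enoate
Conditions: DCC, DMAP (cat.), CH2Cl2, 0 °C → rt
Reagents that add atoms: none
Why: Steglich esterification of an unhindered cinnamic acid with a secondary alcohol, which leaves the E-alkene and the auxiliary stereocentres untouched.

Step 3
Reactants: 3 methyl 3,5-dimethoxy-2-(4-methoxybenzyl)benzoate; 6 8-phenylmenthyl cinnamate
Product: 8 8-phenylmenthyl (3R)-3-(3,5-dimethoxyphenyl)-5,7-dimethoxy-4-(4-methoxyphenyl)-1-oxo-1,2,3,4-tetrahydronaphthalene-2-carboxylate (C-2 and C-4 epimers, partly enolised), via lithium enolate 7 (not isolated)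
Conditions: LiN(i-Pr)2, THF, −78 °C; then 6, −78 → 0 °C; aq. NH4Cl
Reagents that add atoms: none
Why: Staunton–Weinreb annulation (lateral lithiation of the o-benzyl benzoate, Michael addition to the enoate, Dieckmann condensation with loss of methoxide), in which the stacked phenyl ring of the auxiliary shields one enoate face and so sets C-3 (the later C-8b), while C-4 (the later C-7b) and the enolisable C-2 are left undefined on purpose because steps 7 to 9 fix them.

Step 4
Reactants: 9 3-fluoro-5-methoxyphenol
Product: 10 3-fluoro-5-methoxyphenyl N-isopropylcarbamate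
Conditions: i-PrNCO, Et3N (cat.), CH2Cl2, rt
Reagents that add atoms: isopropyl isocyanate, CC(C)N=C=O
Why: Base-catalysed addition of the phenol to the isocyanate (carbamoylation) installs a strong ortho-directing group that can later be removed under mild base.

Step 5
Reactants: 10 3-fluoro-5-methoxyphenyl N-isopropylcarbamate
Product: 11 3-fluoro-5-methoxy-2-(trimethylsilyl)phenyl N-isopropylcarbamate
Conditions: TBSOTf, TMEDA, Et2O, 0 °C → rt; n-BuLi, TMEDA, −78 °C; Me3SiCl, −78 °C → rt; aq. NaHSO4
Reagents that add atoms: chlorotrimethylsilane, C[Si](C)(C)Cl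
Why: Directed ortho-metalation: after temporary N-silylation, carbamate and fluorine together direct lithiation to the carbon between them (the most acidic ring C–H), and the aryllithium is silylated at −78 °C before it can lose LiF.

Step 6
Reactants: 11 3-fluoro-5-methoxy-2-(trimethylsilyl)phenyl N-isopropylcarbamate
Product: 12 3-fluoro-5-methoxy-2-(trimethylsilyl)phenyl trifluoromethanesulfonate
Conditions: DBU, Et2NH, MeCN, 40 °C; then PhNTf2, rt
Reagents that add atoms: N-phenylbis(trifluoromethanesulfonimide), O=S(=O)(N(c1ccccc1)S(=O)(=O)C(F)(F)F)C(F)(F)F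
Why: DBU-induced E1cB cleavage of the N–H carbamate (the isocyanate is trapped by Et2NH) frees the phenoxide, which is triflated in the same flask, the standard access to 2-silylaryl triflate aryne precursors.

Step 7
Reactants: 8 tetralone β-ketoester; 12 2-silylaryl triflate
Product: 14 8-phenylmenthyl 1-fluoro-3,8,10-trimethoxy-6-(3,5-dimethoxyphenyl)-7-(4-methoxyphenyl)-12-oxo-5,6,7,12-tetrahydrodibenzo[a,d][8]annulene-5-carboxylate (C-5/C-6 trans, C-7 both epimers), via aryne 13 (not isolated)
Conditions: CsF, MeCN, 80 °C
Reagents that add atoms: none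
Why: Aryne acyl-alkylation, i.e. insertion of the fluoride-generated aryne into the C(=O)–C(α) bond of the β-ketoester (C-arylation, attack of the aryl anion on the ketone, fragmentation of the benzocyclobutenoxide), expands the six-membered ring to the eight-membered ring; fluorine polarises the aryne so that the enolate carbon bonds meta to F and the acyl group ends ortho to F, and the ester-bearing C-8c equilibrates under the basic conditions to the arrangement trans to the C-8b aryl group.

Step 8
Reactants: 14 eight-membered keto ester
Product: 15 the 7-methoxy derivative of 14 (tertiary methyl ether at C-7b, both epimers)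
Conditions: DDQ, CH2Cl2–MeOH, 0 °C
Reagents that add atoms: methanol, CO
Why: DDQ benzylic oxidation by hydride abstraction from C-7b–H, the only C–H benzylic to both a 4-methoxyphenyl and an ortho,para-dimethoxyaryl ring, with capture of the cation by methanol; both C-7b epimers give the same cation later, so no stereocontrol is needed here.

Step 9
Reactants: 15 7-methoxy keto ester
Product: 16 8-phenylmenthyl 1-fluoro-3,8,10-trimethoxy-6-(3,5-dimethoxyphenyl)-7-(4-methoxyphenyl)-5,6,7,12-tetrahydrodibenzo[a,d][8]annulene-5-carboxylate (H-5/H-6 trans, H-6/H-7 cis)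
Conditions: Et3SiH, CF3CO2H, CH2Cl2, 0 °C → rt
Reagents that add atoms: none
Why: Ionic hydrogenation: acid ionises the tertiary methyl ether to the doubly benzylic C-7b cation, Et3SiH should deliver hydride on the face opposite the vicinal C-8b aryl group (1,2-induction), giving H-7b cis to H-8b, and the diaryl ketone, activated by the para-methoxy group of ring B, is reduced to CH2 in the same flask.

Step 10
Reactants: 16 eight-membered ester
Product: 17 the corresponding 5-carbaldehyde (CHO on C-8c, trans to the C-8b aryl group)
Conditions: i-Bu2AlH, CH2Cl2, −78 °C; aq. potassium sodium tartrate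
Reagents that add atoms: none
Why: Partial reduction of the ester at −78 °C through a stable tetrahedral aluminium alkoxide gives the aldehyde on hydrolysis and releases the auxiliary, while the epimerisable C-8c stays in the thermodynamically preferred trans arrangement.

Step 11
Reactants: 17 aldehyde; 18 4-methoxyphenylmagnesium bromide
Product: 20 (7bR,8bS,8cR,7cR)-fluoro heptamethyl ether: indane-fused dibenzo[8]annulene with C-8a as CH2, F on the ring-B carbon ortho to C-8a, 4-methoxyphenyl on C-7b and C-7c, via carbinol 19 (not isolated)
Conditions: THF, −78 → 0 °C; aq. NH4Cl; then CF3CO2H, CH2Cl2, −20 → 0 °C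
Reagents that add atoms: none
Why: Grignard addition followed by Friedel–Crafts cyclialkylation: the p-methoxybenzylic cation from either carbinol epimer is attacked by the ortho position of ring C (activated ortho and para by methoxy) to close the five-membered ring, and the anisyl group on the new C-7c takes the position trans to ring B on C-8c (all-trans indane).

Step 12
Reactants: 20 fluoro heptamethyl ether; 21 4-methoxybenzaldehyde
Product: 24 (7aS,8aS,7bR,8bS,8cR,7cR)-octa-O-methyl ether of the target, via benzylic potassium species 22 (not isolated), via potassium alkoxide 23 (not isolated)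
Conditions: n-BuLi, KOtBu, 2,2,6,6-tetramethylpiperidine, THF, −78 °C; then 21, −78 °C; then 18-crown-6, −78 → 60 °C
Reagents that add atoms: none
Why: Proposed new method: the mixed lithium–potassium amide deprotonates the one CH2 flanked by two arenes (C-8a, further acidified by the ortho fluorine), the benzylic potassium species 22 adds to the aldehyde carbonyl, and the alkoxide 23, freed from ion pairing by 18-crown-6 and warmed, displaces the ortho fluoride through a Meisenheimer adduct, so a carbon-nucleophile/aryl-electrophile 1,3-pair annulates C=O in a formal [3+2] way; the closest known reaction types are the benzylic metalation–aldehyde addition of toluenes and diarylmethanes, the alkoxide SNAr cyclisation of 2-(2-fluoroaryl)ethanols to dihydrobenzofurans, and the one-pot indole synthesis from 2-fluorotoluenes and nitriles that uses the same metalation, addition, SNAr order. The dihydrofuran closes in the 5-exo-trig mode (oxygen attacks the C–F carbon and the ring-B π bond that breaks lies outside the new ring). At C-8a the eight-membered ring should hold ring A on one face of ring B and the C-7c methine on the other, so the open carbanion lobe is the one pointing toward fluorine roughly in the plane of ring B, and C–C bond formation there leaves hydrogen on the concave face as in the target. At C-7a the anisyl group of the aldehyde should turn away from ring A while the potassium-bound oxygen sits next to fluorine, giving the anti alkoxide and hence the trans-2,3-diaryl ring, whereas the syn alkoxide would have to cyclise through a cis-diaryl transition state and is expected to lag. The step needs site selectivity for the C-8a methylene over the aryl C–H between F and OMe and over the two diarylmethine C–H bonds, which amine-mediated thermodynamic metalation, the secondary and least electron-rich character of C-8a and its ortho fluorine should secure, and one equivalent of base leaves no strong base to open the product by E1cB after fluoride loss.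

Step 13
Reactants: 24 octa-O-methyl ether
Product: 25 target CNP0193760.4, (7aS,8aS,7bR,8bS,8cR,7cR)
Conditions: BBr3, CH2Cl2, −78 °C → rt; then H2O–MeOH
Reagents that add atoms: none
Why: Lewis-acid cleavage of all eight aryl methyl ethers with BBr3 at low temperature, which should not touch the six C–H stereocentres.

## Compound list

1 | methyl 2-bromo-3,5-dimethoxybenzoate | COC(=O)c1cc(OC)cc(OC)c1Br | starting material
2 | (4-methoxybenzyl)zinc chloride | COc1ccc(C[Zn]Cl)cc1 | starting material
3 | methyl 3,5-dimethoxy-2-(4-methoxybenzyl)benzoate | COC(=O)c1cc(OC)cc(OC)c1Cc1ccc(OC)cc1 | intermediate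
4 | (E)-3-(3,5-dimethoxyphenyl)prop-2-enoic acid | COc1cc(/C=C/C(=O)O)cc(OC)c1 | starting material
5 | 8-phenylmenthol, 5-methyl-2-(2-phenylpropan-2-yl)cyclohexan-1-ol (one enantiomer; the SMILES of 5–8, 14–16 and F2 omit the stereocentres of the auxiliary) | CC1CCC(C(C1)O)C(C)(C)c1ccccc1 | starting material
6 | 8-phenylmenthyl (E)-3-(3,5-dimethoxyphenyl)prop-2-enoate | COc1cc(/C=C/C(=O)OC2CC(C)CCC2C(C)(C)c2ccccc2)cc(OC)c1 | intermediate
7 | lithium ester enolate of the Michael adduct of 3 and 6 (not isolated) | COC(=O)c1cc(OC)cc(OC)c1C(c1ccc(OC)cc1)[C@@H](c1cc(OC)cc(OC)c1)C=C([O-])OC1CC(C)CCC1C(C)(C)c1ccccc1.[Li+] | intermediate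
8 | 8-phenylmenthyl (3R)-3-(3,5-dimethoxyphenyl)-5,7-dimethoxy-4-(4-methoxyphenyl)-1-oxo-1,2,3,4-tetrahydronaphthalene-2-carboxylate (C-2, C-4 epimers) | O=C1c2cc(OC)cc(OC)c2C(c2ccc(OC)cc2)[C@@H](c2cc(OC)cc(OC)c2)C1C(=O)OC1CC(C)CCC1C(C)(C)c1ccccc1 | intermediate
9 | 3-fluoro-5-methoxyphenol | COc1cc(O)cc(F)c1 | starting material
10 | 3-fluoro-5-methoxyphenyl N-isopropylcarbamate | COc1cc(OC(=O)NC(C)C)cc(F)c1 | intermediate
11 | 3-fluoro-5-methoxy-2-(trimethylsilyl)phenyl N-isopropylcarbamate | COc1cc(OC(=O)NC(C)C)c([Si](C)(C)C)c(F)c1 | intermediate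
12 | 3-fluoro-5-methoxy-2-(trimethylsilyl)phenyl trifluoromethanesulfonate | COc1cc(OS(=O)(=O)C(F)(F)F)c([Si](C)(C)C)c(F)c1 | intermediate
13 | 3-fluoro-5-methoxybenzyne (not isolated) | COC1=CC#CC(F)=C1 | intermediate
14 | 8-phenylmenthyl 1-fluoro-3,8,10-trimethoxy-6-(3,5-dimethoxyphenyl)-7-(4-methoxyphenyl)-12-oxo-5,6,7,12-tetrahydrodibenzo[a,d][8]annulene-5-carboxylate (5,6-trans; C-7 epimers) | O=C1c2cc(OC)cc(OC)c2C(c2ccc(OC)cc2)[C@@H](c2cc(OC)cc(OC)c2)[C@H](C(=O)OC2CC(C)CCC2C(C)(C)c2ccccc2)c2cc(OC)cc(F)c21 | intermediate
15 | 7-methoxy derivative of 14 (C-7 epimers) | O=C1c2cc(OC)cc(OC)c2C(OC)(c2ccc(OC)cc2)[C@@H](c2cc(OC)cc(OC)c2)[C@H](C(=O)OC2CC(C)CCC2C(C)(C)c2ccccc2)c2cc(OC)cc(F)c21 | intermediate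
16 | 8-phenylmenthyl 1-fluoro-3,8,10-trimethoxy-6-(3,5-dimethoxyphenyl)-7-(4-methoxyphenyl)-5,6,7,12-tetrahydrodibenzo[a,d][8]annulene-5-carboxylate (H-5/H-6 trans, H-6/H-7 cis) | COc1ccc([C@@H]2c3c(OC)cc(OC)cc3Cc3c(F)cc(OC)cc3[C@@H](C(=O)OC3CC(C)CCC3C(C)(C)c3ccccc3)[C@@H]2c2cc(OC)cc(OC)c2)cc1 | intermediate
17 | 1-fluoro-3,8,10-trimethoxy-6-(3,5-dimethoxyphenyl)-7-(4-methoxyphenyl)-5,6,7,12-tetrahydrodibenzo[a,d][8]annulene-5-carbaldehyde (H-5/H-6 trans, H-6/H-7 cis) | COc1ccc([C@@H]2c3c(OC)cc(OC)cc3Cc3c(F)cc(OC)cc3[C@@H](C=O)[C@@H]2c2cc(OC)cc(OC)c2)cc1 | intermediate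
18 | 4-methoxyphenylmagnesium bromide | COc1ccc([Mg]Br)cc1 | starting material
19 | (4-methoxyphenyl)(annulen-5-yl)methanol from 17, both carbinol epimers (not isolated) | COc1ccc([C@@H]2c3c(OC)cc(OC)cc3Cc3c(F)cc(OC)cc3[C@@H](C(O)c3ccc(OC)cc3)[C@@H]2c2cc(OC)cc(OC)c2)cc1 | intermediate
20 | (7bR,8bS,8cR,7cR)-fluoro heptamethyl ether (indane-fused dibenzo[8]annulene, C-8a = CH2, F ortho to C-8a on ring B) | COc1ccc([C@@H]2c3c(OC)cc(OC)cc3Cc3c(F)cc(OC)cc3[C@H]3[C@H](c4ccc(OC)cc4)c4c(OC)cc(OC)cc4[C@H]23)cc1 | intermediate
21 | 4-methoxybenzaldehyde | COc1ccc(C=O)cc1 | starting material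
22 | C-8a benzylic potassium species of 20 (not isolated) | COc1ccc([C@@H]2c3c(OC)cc(OC)cc3[CH-]c3c(F)cc(OC)cc3[C@H]3[C@H](c4ccc(OC)cc4)c4c(OC)cc(OC)cc4[C@H]23)cc1.[K+] | intermediate
23 | potassium alkoxide of the aldehyde adduct, anti at C-8a/C-7a (not isolated) | COc1ccc([C@@H]2c3c(OC)cc(OC)cc3[C@H]([C@H]([O-])c3ccc(OC)cc3)c3c(F)cc(OC)cc3[C@H]3[C@H](c4ccc(OC)cc4)c4c(OC)cc(OC)cc4[C@H]23)cc1.[K+] | intermediate
24 | (7aS,8aS,7bR,8bS,8cR,7cR)-octa-O-methyl ether of the target | COc1ccc([C@@H]2c3c(OC)cc(OC)cc3[C@H]3c4c(cc(OC)cc4[C@H]4[C@H](c5ccc(OC)cc5)c5c(OC)cc(OC)cc5[C@H]24)O[C@@H]3c2ccc(OC)cc2)cc1 | intermediate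
25 | CNP0193760.4 | Oc1ccc([C@@H]2c3c(O)cc(O)cc3[C@H]3c4c(cc(O)cc4[C@H]4[C@H](c5ccc(O)cc5)c5c(O)cc(O)cc5[C@H]24)O[C@@H]3c2ccc(O)cc2)cc1 | target

## Step count and risks

Total step count: 13. Longest linear sequence: 10 steps (steps 4 to 13, from 9).

Steps most likely to fail:

Step 12 (proposed new method). The metalation may go to the ring C–H between F and OMe with loss of fluoride to an aryne. The fluoride displacement on the electron-rich ring may also be slow enough for the alkoxide to revert or eliminate, and facial control at C-7a may be poor. The fallback separates the two bond formations and uses known chemistry. It sets out from 20: the same metalation and aldehyde addition are quenched at −78 °C with acetic acid and the fluoro alcohol F1 is isolated, its anti isomer being purified. The ring is then closed by the elimination–addition mode: excess LiN(i-Pr)2 in THF, −78 → 0 °C, lithiates the position between F and OMe, LiF is lost, and the tethered alkoxide adds to the aryne (known aryne cyclisation of alkoxides). This does not depend on the electronics of ring B and comes back to the route at 24.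

Step 9. The C-7b cation may be intercepted by the neighbouring ketone oxygen to give a bridged ether, or may lose the C-8b proton to a stilbene, which would erase C-8b. The fallback avoids any cation at C-7b and sets out from 14 (step 8 is skipped). KN(SiMe3)2 (2.2 equivalents, THF, −78 °C) forms the ester enolate and the lateral dienolate of the o-alkyl diaryl ketone. Kinetic protonation with 2,6-di-tert-butylphenol on the face away from the C-8b aryl group, followed by brief DBU treatment to return C-8c to the trans arrangement, should give the single C-7b epimer F2. Et3SiH/CF3CO2H then reduces only the diaryl ketone, and the route is rejoined at 16.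

Step 3. The hindered dienolate may add slowly to the bulky enoate (retro-Michael), or the auxiliary may discriminate poorly between the enoate faces. The fallback replaces asymmetric induction by resolution and sets out from 3. The annulation is run with methyl (E)-3-(3,5-dimethoxyphenyl)prop-2-enoate to give the racemic methyl β-ketoester F3. Transesterification with 5 (DMAP, toluene, reflux, by way of the acylketene) gives the two C-3 diastereomeric 8-phenylmenthyl esters, which are separated by crystallisation or chromatography; the (3R) ester is 8.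

Further compounds
F1 | step 12 | fluoro alcohol: anti adduct of 20 and 4-methoxybenzaldehyde at C-8a | COc1ccc([C@@H]2c3c(OC)cc(OC)cc3[C@H]([C@H](O)c3ccc(OC)cc3)c3c(F)cc(OC)cc3[C@H]3[C@H](c4ccc(OC)cc4)c4c(OC)cc(OC)cc4[C@H]23)cc1
F2 | step 9 | keto ester 14 as the single C-7 epimer (H-6/H-7 cis) | O=C1c2cc(OC)cc(OC)c2[C@@H](c2ccc(OC)cc2)[C@@H](c2cc(OC)cc(OC)c2)[C@H](C(=O)OC2CC(C)CCC2C(C)(C)c2ccccc2)c2cc(OC)cc(F)c21
F3 | step 3 | racemic methyl 3-(3,5-dimethoxyphenyl)-5,7-dimethoxy-4-(4-methoxyphenyl)-1-oxo-1,2,3,4-tetrahydronaphthalene-2-carboxylate | O=C1c2cc(OC)cc(OC)c2C(c2ccc(OC)cc2)C(c2cc(OC)cc(OC)c2)C1C(=O)OC
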